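The target is a 3,3''-biflavanone whose ring C (unit 1, 4-methoxyphenyl) is 2,3-trans and whose ring C'' (unit 2, 4-hydroxyphenyl) is 2'',3''-cis: C2(S)–C3(R)–C3''(S)–C2''(S). That array equals syn addition of two acyl groups to a Z C3=C3'' alkene flanked by two S aryl ether carbons. One palladium-catalysed double carbonylation of a Z-enediol bis(aryl ether), iodinated on the unit 1 ether only, forms C4a–C4, C4–C3 and C3''–C4'', closes ring C and sets C3 and C3''. Friedel–Crafts closure of ring C'' and deprotection finish the synthesis.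

Key step: step 9

Atom labels: unit 1 is the 4-methoxyphenyl flavanone (O1, C2, C3, C4, C4a, C8a; ring A, ring C); unit 2 is the 4-hydroxyphenyl flavanone (same labels double-primed).
Assumption: (R,R)-ProPhenol is taken as the antipode that delivers the alkynyl group to the Re face of aryl aldehydes; if Mosher ester analysis of the first propargylic alcohol shows the opposite sense, the (S,S) ligand is used in steps 2 and 5.

Step 1
Reactants: 1 4-hydroxybenzaldehyde
Product: 2 4-(methoxymethoxy)benzaldehyde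
Conditions: MOMCl, K2CO3, acetone, 0 °C to rt
Reagents that add atoms: chloromethyl methyl ether, COCCl
Why: Williamson-type O-alkylation of the phenoxide by the α-chloro ether (MOM protection) is fast and leaves the aldehyde alone; no stereocentre is formed.

Step 2
Reactants: 2 4-(methoxymethoxy)benzaldehyde; 3 trimethylsilylacetylene
Product: 6 (R)-1-[4-(methoxymethoxy)phenyl]prop-2-yn-1-ol, via methyl(trimethylsilylethynyl)zinc 4 (not isolated), via silylated S carbinol 5 (not isolated)
Conditions: Me2Zn, (R,R)-ProPhenol (10 mol %), Ph3PO (20 mol %), toluene, 0 °C; aq NH4Cl; then K2CO3, MeOH, rt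
Reagents that add atoms: none
Why: Asymmetric alkynylation by the dinuclear zinc catalyst formed from Me2Zn and ProPhenol adds the acetylide to the Re face of the aryl aldehyde and so sets the S carbinol of 5, and K2CO3 methanolysis of the C–Si bond then gives 6 unchanged in space (the descriptor becomes R only because ethynyl ranks below aryl).

Step 3
Reactants: 7 phloroglucinol
Product: 8 3,5-bis(methoxymethoxy)phenol
Conditions: MOMCl (2 equiv), i-Pr2NEt, CH2Cl2/DMF, 0 °C; chromatography
Reagents that add atoms: chloromethyl methyl ether, COCCl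
Why: Statistical double O-alkylation (MOM protection) of the threefold symmetric triol, in which every bis-ether is the same compound and the mono- and tris-ethers are removed by chromatography; no stereocentre.

Step 4
Reactants: 6 (R)-1-[4-(methoxymethoxy)phenyl]prop-2-yn-1-ol; 8 3,5-bis(methoxymethoxy)phenol
Product: 9 1-[[(1S)-1-[4-(methoxymethoxy)phenyl]prop-2-yn-1-yl]oxy]-3,5-bis(methoxymethoxy)benzene
Conditions: PPh3, DIAD, toluene, −20 °C to rt
Reagents that add atoms: none
Why: Mitsunobu etherification, in which the phenol (pKa about 9) displaces the activated propargylic oxygen by SN2 with inversion and so turns the R carbinol into the S ether centre C2'', the electron-poor alkynyl group holding back ionisation.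

Step 5
Reactants: 9 the (S)-propargylic aryl ether of step 4; 10 4-methoxybenzaldehyde (1.5 equiv)
Product: 12 (1S,4R)-4-[3,5-bis(methoxymethoxy)phenoxy]-1-(4-methoxyphenyl)-4-[4-(methoxymethoxy)phenyl]but-2-yn-1-ol, via alkynyl(methyl)zinc 11 (not isolated)
Conditions: Me2Zn, (R,R)-ProPhenol (20 mol %), Ph3PO, toluene, 0 °C; aq NH4Cl
Reagents that add atoms: none
Why: The same zinc–ProPhenol asymmetric alkynylation, now with the terminal alkyne 9, adds to the Re face of 10 under catalyst control and sets the S carbinol at C2, the C2'' centre across the alkyne having no influence.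

Step 6
Reactants: 8 3,5-bis(methoxymethoxy)phenol
Product: 13 2-iodo-3,5-bis(methoxymethoxy)phenol
Conditions: NIS (1.0 equiv), CH2Cl2, −40 to 0 °C
Reagents that add atoms: N-iodosuccinimide, O=C1CCC(=O)N1I
Why: Electrophilic aromatic iodination of the activated phenol should go to one of the two equivalent carbons ortho to the free hydroxyl, which are less crowded than the carbon between the two MOM ethers, and the minor 4-iodo isomer is removed by chromatography.

Step 7
Reactants: 12 the (1S,4R)-alkynol; 13 2-iodo-3,5-bis(methoxymethoxy)phenol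
Product: 14 1-[[(1R,4R)-4-[3,5-bis(methoxymethoxy)phenoxy]-1-(4-methoxyphenyl)-4-[4-(methoxymethoxy)phenyl]but-2-yn-1-yl]oxy]-2-iodo-3,5-bis(methoxymethoxy)benzene
Conditions: PPh3, DIAD, toluene, −20 °C to rt
Reagents that add atoms: none
Why: Mitsunobu etherification with the acidic ortho-iodinated phenol inverts the C2 carbinol by SN2 (S carbinol to the ether centre that is R in 14), low temperature and toluene disfavouring ionisation of the 4-methoxybenzylic position.

Step 8
Reactants: 14 the (1R,4R)-bis(aryl ether) alkyne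
Product: 15 1-[[(1S,2Z,4S)-4-[3,5-bis(methoxymethoxy)phenoxy]-1-(4-methoxyphenyl)-4-[4-(methoxymethoxy)phenyl]but-2-en-1-yl]oxy]-2-iodo-3,5-bis(methoxymethoxy)benzene
Conditions: H2 (1 atm), Pd/CaCO3 poisoned with Pb(OAc)2, quinoline, EtOAc, rt
Reagents that add atoms: none
Why: Lindlar-type semihydrogenation delivers both hydrogens syn on the lead-poisoned palladium surface and stops at the Z alkene, while the hindered, electron-rich aryl iodide and the two ether centres are untouched (their descriptors change to S only because vinyl ranks below aryl).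

Step 9
Reactants: 15 the (1S,2Z,4S)-bis(aryl ether) alkene
Product: 18 methyl (2S,3S)-2-[(2S,3R)-5,7-bis(methoxymethoxy)-2-(4-methoxyphenyl)-4-oxochroman-3-yl]-3-[3,5-bis(methoxymethoxy)phenoxy]-3-[4-(methoxymethoxy)phenyl]propanoate, via aroylpalladium iodide ArC(O)PdI(PPh3)2 16 (not isolated), via C3'' alkylpalladium iodide RPdI(PPh3)2 17 (not isolated)
Conditions: Pd(PPh3)4 (10 mol %), CO (40 atm), MeOH (10 equiv), i-Pr2NEt (2 equiv), MeCN/toluene 1:1, 80 °C
Reagents that add atoms: carbon monoxide, [C-]#[O+]; methanol, CO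
Why: Proposed new method: Zerovalent palladium adds oxidatively to the ring A C–I bond and takes up CO to give the aroyl complex 16, which adds syn across the Z C3=C3'' alkene (C4a–C4 and C4–C3 formed, ring C closed 6-exo-trig), and the C3'' alkylpalladium 17, held as a five-membered chelate by the new C4 carbonyl, inserts a second CO with retention and is cleaved by methanol (C3''–C4''), which returns zerovalent palladium. The closest known reaction type is the cyclic acylpalladation of terminal and 1,1-disubstituted alkenes by 2-iodoaryl tethers under CO pressure with alkoxycarbonylative trapping; a Z-1,2-disubstituted alkene flanked by two allylic aryl ethers has not been used. C3 is set by allylic 1,3-strain: the Z alkene keeps C2–H in the alkene plane, so O1 and the 4-methoxyphenyl group lie on opposite faces and the O1-tethered aroyl group reaches C3 only on the face that makes ring C trans (2S,3R). C3'' is set by the syn insertion itself, which places palladium and then C4'' on the face of C3'' that matches C4 and, with C2'' being S, gives 3''S, the cis relation of the later ring C''. The step needs CO uptake to outrun 5-exo carbopalladation, ring closure to outrun methanolysis of 16, and the second CO uptake to outrun β-hydride or β-aryloxide loss and allylic ionisation; 40 atm of CO, the doubly ortho-substituted and therefore slowly solvolysed aroyl group, the small excess of methanol, the chelate in 17 and the crowded alkene should secure this. The iodide sits on the unit 1 ether only, which decides that unit 1 becomes the trans ring.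

Step 10
Reactants: 18 the methyl ester of step 9
Product: 20 (2S,3S)-2-[(2S,3R)-5,7-bis(methoxymethoxy)-2-(4-methoxyphenyl)-4-oxochroman-3-yl]-3-[3,5-bis(methoxymethoxy)phenoxy]-3-[4-(methoxymethoxy)phenyl]propanoic acid, via trimethylstannyl ester 19 (not isolated)
Conditions: Me3SnOH (8 equiv), ClCH2CH2Cl, 80 °C; then cold 0.1 M aq HCl wash
Reagents that add atoms: trimethyltin hydroxide, C[Sn](C)(C)O
Why: Me3SnOH ester cleavage (acyl substitution by a weakly basic tin hydroxide, the stannyl ester 19 being protonated on work-up) hydrolyses methyl esters without epimerising α-centres or eliminating β-aryloxy groups, so C3 and C3'' should be kept.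

Step 11
Reactants: 20 the acid of step 10
Product: 22 (2S,3R)-3-[(2S,3S)-5,7-bis(methoxymethoxy)-2-[4-(methoxymethoxy)phenyl]-4-oxochroman-3-yl]-5,7-bis(methoxymethoxy)-2-(4-methoxyphenyl)chroman-4-one, via mixed trifluoroacetic anhydride 21 (not isolated)
Conditions: (CF3CO)2O, CH2Cl2, 0 °C
Reagents that add atoms: none
Why: Intramolecular Friedel–Crafts acylation through the mixed anhydride 21 attacks either of the two equivalent carbons ortho to O1'' of the phloroglucinol-type ring (six-membered ring C''), and since no bond to C2'' or C3'' is broken the ring is closed cis.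

Step 12
Reactants: 22 the penta-MOM biflavanone
Product: 23 (2S,3R)-3-[(2S,3S)-5,7-dihydroxy-2-(4-hydroxyphenyl)-4-oxochroman-3-yl]-5,7-dihydroxy-2-(4-methoxyphenyl)chroman-4-one (CNP0196568.6)
Conditions: HCl (2 M in MeOH), THF, 25–40 °C
Reagents that add atoms: none
Why: Acid-catalysed acetal exchange with methanol removes the five MOM ethers, and the mild temperature should keep the cis ring C'' from epimerising at C3''; no bond to a stereocentre is touched.

Compound list
1 | 4-hydroxybenzaldehyde | O=Cc1ccc(O)cc1 | starting material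
2 | 4-(methoxymethoxy)benzaldehyde | COCOc1ccc(C=O)cc1 | intermediate
3 | trimethylsilylacetylene | C#C[Si](C)(C)C | starting material
4 | methyl[(trimethylsilyl)ethynyl]zinc | C[Zn]C#C[Si](C)(C)C | intermediate
5 | (S)-1-[4-(methoxymethoxy)phenyl]-3-(trimethylsilyl)prop-2-yn-1-ol | C[Si](C)(C)C#C[C@@H](O)c1ccc(OCOC)cc1 | intermediate
6 | (R)-1-[4-(methoxymethoxy)phenyl]prop-2-yn-1-ol | C#C[C@@H](O)c1ccc(OCOC)cc1 | intermediate
7 | phloroglucinol (benzene-1,3,5-triol) | Oc1cc(O)cc(O)c1 | starting material
8 | 3,5-bis(methoxymethoxy)phenol | COCOc1cc(O)cc(OCOC)c1 | intermediate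
9 | 1-[[(1S)-1-[4-(methoxymethoxy)phenyl]prop-2-yn-1-yl]oxy]-3,5-bis(methoxymethoxy)benzene | C#C[C@H](Oc1cc(OCOC)cc(OCOC)c1)c1ccc(OCOC)cc1 | intermediate
10 | 4-methoxybenzaldehyde | COc1ccc(C=O)cc1 | starting material
11 | methyl[(3R)-3-[3,5-bis(methoxymethoxy)phenoxy]-3-[4-(methoxymethoxy)phenyl]prop-1-yn-1-yl]zinc | C[Zn]C#C[C@H](Oc1cc(OCOC)cc(OCOC)c1)c1ccc(OCOC)cc1 | intermediate
12 | (1S,4R)-4-[3,5-bis(methoxymethoxy)phenoxy]-1-(4-methoxyphenyl)-4-[4-(methoxymethoxy)phenyl]but-2-yn-1-ol | COc1ccc([C@H](O)C#C[C@H](Oc2cc(OCOC)cc(OCOC)c2)c2ccc(OCOC)cc2)cc1 | intermediate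
13 | 2-iodo-3,5-bis(methoxymethoxy)phenol | COCOc1cc(O)c(I)c(OCOC)c1 | intermediate
14 | 1-[[(1R,4R)-4-[3,5-bis(methoxymethoxy)phenoxy]-1-(4-methoxyphenyl)-4-[4-(methoxymethoxy)phenyl]but-2-yn-1-yl]oxy]-2-iodo-3,5-bis(methoxymethoxy)benzene | COc1ccc([C@@H](Oc2cc(OCOC)cc(OCOC)c2I)C#C[C@H](Oc2cc(OCOC)cc(OCOC)c2)c2ccc(OCOC)cc2)cc1 | intermediate
15 | 1-[[(1S,2Z,4S)-4-[3,5-bis(methoxymethoxy)phenoxy]-1-(4-methoxyphenyl)-4-[4-(methoxymethoxy)phenyl]but-2-en-1-yl]oxy]-2-iodo-3,5-bis(methoxymethoxy)benzene (precursor of the key step) | COc1ccc([C@@H](Oc2cc(OCOC)cc(OCOC)c2I)/C=C\[C@H](Oc2cc(OCOC)cc(OCOC)c2)c2ccc(OCOC)cc2)cc1 | intermediate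
16 | aroylpalladium iodide ArC(O)PdI(PPh3)2 of divalent palladium, formed from 15 by oxidative addition and CO insertion | COc1ccc([C@@H](Oc2cc(OCOC)cc(OCOC)c2C(=O)[Pd-2](I)([P+](c3ccccc3)(c3ccccc3)c3ccccc3)[P+](c3ccccc3)(c3ccccc3)c3ccccc3)/C=C\[C@H](Oc2cc(OCOC)cc(OCOC)c2)c2ccc(OCOC)cc2)cc1 | intermediate
17 | C3'' alkylpalladium iodide RPdI(PPh3)2 of divalent palladium, the ring-closed trans-flavanone with palladium on C3'' | COc1ccc([C@H]2Oc3cc(OCOC)cc(OCOC)c3C(=O)[C@@H]2[C@H]([Pd-2](I)([P+](c4ccccc4)(c4ccccc4)c4ccccc4)[P+](c4ccccc4)(c4ccccc4)c4ccccc4)[C@H](Oc2cc(OCOC)cc(OCOC)c2)c2ccc(OCOC)cc2)cc1 | intermediate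
18 | methyl (2S,3S)-2-[(2S,3R)-5,7-bis(methoxymethoxy)-2-(4-methoxyphenyl)-4-oxochroman-3-yl]-3-[3,5-bis(methoxymethoxy)phenoxy]-3-[4-(methoxymethoxy)phenyl]propanoate (product of the key step) | COc1ccc([C@H]2Oc3cc(OCOC)cc(OCOC)c3C(=O)[C@@H]2[C@H](C(=O)OC)[C@H](Oc2cc(OCOC)cc(OCOC)c2)c2ccc(OCOC)cc2)cc1 | intermediate
19 | trimethylstannyl ester of acid 20 | COc1ccc([C@H]2Oc3cc(OCOC)cc(OCOC)c3C(=O)[C@@H]2[C@H](C(=O)O[Sn](C)(C)C)[C@H](Oc2cc(OCOC)cc(OCOC)c2)c2ccc(OCOC)cc2)cc1 | intermediate
20 | (2S,3S)-2-[(2S,3R)-5,7-bis(methoxymethoxy)-2-(4-methoxyphenyl)-4-oxochroman-3-yl]-3-[3,5-bis(methoxymethoxy)phenoxy]-3-[4-(methoxymethoxy)phenyl]propanoic acid | COc1ccc([C@H]2Oc3cc(OCOC)cc(OCOC)c3C(=O)[C@@H]2[C@H](C(=O)O)[C@H](Oc2cc(OCOC)cc(OCOC)c2)c2ccc(OCOC)cc2)cc1 | intermediate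
21 | mixed anhydride of acid 20 with trifluoroacetic acid | COc1ccc([C@H]2Oc3cc(OCOC)cc(OCOC)c3C(=O)[C@@H]2[C@H](C(=O)OC(=O)C(F)(F)F)[C@H](Oc2cc(OCOC)cc(OCOC)c2)c2ccc(OCOC)cc2)cc1 | intermediate
22 | (2S,3R)-3-[(2S,3S)-5,7-bis(methoxymethoxy)-2-[4-(methoxymethoxy)phenyl]-4-oxochroman-3-yl]-5,7-bis(methoxymethoxy)-2-(4-methoxyphenyl)chroman-4-one | COc1ccc([C@H]2Oc3cc(OCOC)cc(OCOC)c3C(=O)[C@@H]2[C@@H]2C(=O)c3c(OCOC)cc(OCOC)cc3O[C@@H]2c2ccc(OCOC)cc2)cc1 | intermediate
23 | (2S,3R)-3-[(2S,3S)-5,7-dihydroxy-2-(4-hydroxyphenyl)-4-oxochroman-3-yl]-5,7-dihydroxy-2-(4-methoxyphenyl)chroman-4-one (CNP0196568.6) | COc1ccc([C@H]2Oc3cc(O)cc(O)c3C(=O)[C@@H]2[C@@H]2C(=O)c3c(O)cc(O)cc3O[C@@H]2c2ccc(O)cc2)cc1 | target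

Total step count: 12. Longest linear sequence: 10 steps (1, 2, 4, 5, 7, 8, 9, 10, 11, 12).

Steps most likely to fail

Step 9 (Proposed new method). The cascade can leak through solvolysis of the aroyl complex before ring closure, through carbopalladation before CO uptake, or through β-elimination or allylic ionisation at the alkylpalladium stage. The crowded alkene may also simply fail to insert. The fallback uses known chemistry and runs from 12 back to 22. Alkynol 12 is etherified with the iodine-free phenol 8 (PPh3, DIAD, toluene, as in step 7, with inversion) to give the (1R,4R)-bis(aryl ether) alkyne F1. H2 over Pd/CaCO3 poisoned with Pb(OAc)2 then gives the (1S,2Z,4S)-alkene F2. Oxidative bis(methoxycarbonylation) with divalent palladium (Pd(OCOCF3)2, N,N'-bis(2,6-dimethylphenyl)butane-2,3-diimine, p-benzoquinone, CO 4 bar, MeOH/THF, 20 °C) is a stereospecific syn addition known for Z-1,2-disubstituted alkenes. It should give the (2R,3S)-succinate F3, in which C4 and C4'' are arranged as in 18. No tether chooses the alkene face here, so the face isomer, the (2S,3R)-succinate F4, is expected in a similar amount; it would put the 4-methoxyphenyl group on the cis ring and is removed by chromatography. Me3SnOH cleaves both esters of F3 to the diacid F5, and (CF3CO)2O closes ring C and ring C'' by twofold Friedel–Crafts acylation to 22.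

Step 8. Hydrogenolysis of the C–I bond, stalling of the poisoned catalyst by the aryl iodide, or reduction past the alkene stage can spoil the semihydrogenation. The fallback runs from 12 back to 15 and reduces the alkyne before iodine is present. H2 over Pd/CaCO3 poisoned with Pb(OAc)2 with quinoline converts 12 into the (1R,2Z,4S)-alkenol F6. Mitsunobu etherification of F6 with 13 (PPh3, DIAD, toluene, −20 °C), an SN2 displacement with inversion at the allylic carbinol, then gives 15. The price is possible SN2′ attack and easier ionisation at the allylic position.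

Step 10. Attack at the congested ester carbonyl may be slow, and prolonged heating could bring base-induced loss of the β-aryloxy group or opening of ring C. The fallback runs from 18 back to 20 and cuts the O–CH3 bond instead of attacking the acyl carbon. LiI in refluxing EtOAc dealkylates by SN2 at the methyl group, a non-basic method for hindered methyl esters, and acidification on work-up gives 20.

Further compounds
F1 | step 9 | (1R,4R)-1,4-bis[3,5-bis(methoxymethoxy)phenoxy]-1-(4-methoxyphenyl)-4-[4-(methoxymethoxy)phenyl]but-2-yne | COc1ccc([C@@H](Oc2cc(OCOC)cc(OCOC)c2)C#C[C@H](Oc2cc(OCOC)cc(OCOC)c2)c2ccc(OCOC)cc2)cc1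
F2 | step 9 | (1S,2Z,4S)-1,4-bis[3,5-bis(methoxymethoxy)phenoxy]-1-(4-methoxyphenyl)-4-[4-(methoxymethoxy)phenyl]but-2-ene | COc1ccc([C@@H](Oc2cc(OCOC)cc(OCOC)c2)/C=C\[C@H](Oc2cc(OCOC)cc(OCOC)c2)c2ccc(OCOC)cc2)cc1
F3 | step 9 | dimethyl (2R,3S)-2-[(S)-[3,5-bis(methoxymethoxy)phenoxy](4-methoxyphenyl)methyl]-3-[(S)-[3,5-bis(methoxymethoxy)phenoxy][4-(methoxymethoxy)phenyl]methyl]butanedioate | COc1ccc([C@@H](Oc2cc(OCOC)cc(OCOC)c2)[C@H](C(=O)OC)[C@H](C(=O)OC)[C@H](Oc2cc(OCOC)cc(OCOC)c2)c2ccc(OCOC)cc2)cc1
F4 | step 9 | dimethyl (2S,3R)-2-[(S)-[3,5-bis(methoxymethoxy)phenoxy](4-methoxyphenyl)methyl]-3-[(S)-[3,5-bis(methoxymethoxy)phenoxy][4-(methoxymethoxy)phenyl]methyl]butanedioate (face isomer of F3) | COc1ccc([C@@H](Oc2cc(OCOC)cc(OCOC)c2)[C@@H](C(=O)OC)[C@@H](C(=O)OC)[C@H](Oc2cc(OCOC)cc(OCOC)c2)c2ccc(OCOC)cc2)cc1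
F5 | step 9 | (2R,3S)-2-[(S)-[3,5-bis(methoxymethoxy)phenoxy](4-methoxyphenyl)methyl]-3-[(S)-[3,5-bis(methoxymethoxy)phenoxy][4-(methoxymethoxy)phenyl]methyl]butanedioic acid | COc1ccc([C@@H](Oc2cc(OCOC)cc(OCOC)c2)[C@H](C(=O)O)[C@H](C(=O)O)[C@H](Oc2cc(OCOC)cc(OCOC)c2)c2ccc(OCOC)cc2)cc1
F6 | step 8 | (1R,2Z,4S)-4-[3,5-bis(methoxymethoxy)phenoxy]-1-(4-methoxyphenyl)-4-[4-(methoxymethoxy)phenyl]but-2-en-1-ol | COc1ccc([C@H](O)/C=C\[C@H](Oc2cc(OCOC)cc(OCOC)c2)c2ccc(OCOC)cc2)cc1
F0 | step 10 | none | none
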